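**Earlier plateaus.** Sunday's run, charged with L at 0.840 of the J charge, stood at Q 34.0% of the J charge after 60.0 min. Thursday's run, charged at 1.84, stood at Q 69.6% and gained 0.3 percentage points over its last interval, so plateaus can stand in for the ends of the new flasks.

the same everywhere: J 0.050 M; Z 25 µM

| charge | L | E | remark | time |
|---|---|---|---|---|
| Sunday's | 0.042 M | 0.050 M | run made earlier |  |
| Thursday's | 0.092 M | 0.050 M | run made earlier |  |
| south | 0.0350 M | 0.0500 M |  | 80 min |
| north-west | 0.0700 M | 0.0500 M |  | 80 min |

| run | time / min | J / % | Q / % |
|---|---|---|---|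
| Sunday's | 5.00 | 78.2 | 21.1 |
| Sunday's | 8.00 | 74.2 | 25.9 |
| Sunday's | 12.0 | 70.7 | 28.9 |
| Sunday's | 20.0 | 68.4 | 31.8 |
| Sunday's | 30.0 | 66.8 | 32.7 |
| Sunday's | 60.0 | 65.9 | 34.0 |
| Thursday's | 10.0 | 45.3 | 55.1 |
| Thursday's | 20.0 | 36.0 | 63.8 |
| Thursday's | 30.0 | 32.9 | 67.1 |
| Thursday's | 40.0 | 31.8 | 68.5 |
| Thursday's | 50.0 | 30.9 | 69.3 |
| Thursday's | 60.0 | 29.8 | 69.6 |

(standard deviation of a reading: 0.3 percentage points)



- which of these there is most of at the end, counted by the J in it, south (Q / J)
- which of these there is most of at the end, counted by the J in it, north-west (Q / J)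
- the largest of these amounts at the end, in percent of the J charged, south
- the largest of these amounts at the end, in percent of the J charged, north-west

**Bench rule.** Sunday's plateau, as a reading, gives 2.47 for the L price, which is the L charged per Q found at the plateau, both as fractions of the J charge. This one mean replaces whatever the ratio does along the curve, and the Q fraction expected at the end is then the L fraction divided by the price. South, at 0.700, gets Q 28.3%, which leaves J 71.7%, and north-west, at 1.40, gets Q 56.7%.

**Its border.** The rule ends where the L fraction reaches the price, since the division there gives Q equal to the whole J charge. The mean can be checked against Thursday's run, for which the division gives Q 74.5%, and this overshoots the reading by 4.9 points. Thursday's own price is 2.64, higher than Sunday's, and it gives north-west 53.0%. My reckoning therefore commits to J as the larger part in south, at 71.7%, and to Q as the larger part in north-west, between that lower figure and 56.7%.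

**The forecast.** It gives J at 71.5% for south and Q at 55% for north-west, with the picture that “E competes for L”.

**The result.** South ends with J at 71.5% and Q at 28.4%, and north-west ends with Q at 56.5% and J at 43.5%.

    Z + Q → D (k = 0.0210 L mol⁻¹ s⁻¹)
    J + L + Z → Z + Q (k = 1400 L² mol⁻² s⁻¹)
    E + L + Z → Z + G (k = 2200 L² mol⁻² s⁻¹)
    2 Z → X (k = 15.0 L mol⁻¹ s⁻¹)

**Past the border.** These ends put the L price at 2.46 in south and 2.48 in north-west. The neighbour of south charged with 0.14 M of L carries an L fraction of 2.80, above the price, so the same division gives Q 113%, more than the J charged. That neighbour ends with Q at 88.7%, J at 11.2%, and L at 33.7% of its own charge.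

The data are simulated with made-up constants, and the scatter is random.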